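## Analysis of the target

The target is a 9,13;15,16-diepoxylabdane. Rings A and B form a trans-decalin. C9 is the spiro atom of a tetrahydrofuran (ring C: C9, C11, C12, C13, O), and C13 is in turn the spiro atom of a 2,3-dihydrofuran (ring D: C13, C14=C15, O, C16). There are six stereocentres. C4, C5, C10, C9 and C8 are contiguous and four of them are fully substituted. C13 is a remote quaternary ether carbon, not a ketal, so it cannot be equilibrated and must be set deliberately. The relationships are: 5α-H and 10β-CH3 (trans fusion); the C19 hydroxymethyl on C4 is β and axial, syn to the C10 methyl; the 8β-acetoxy group is axial and anti-periplanar to the axial 9α-oxygen; C11 is β; C13 is R. The sensitive groups are the cyclic enol ether of ring D (acid), the tertiary α-acetoxy ketone (base, acyl transfer) and the free neopentyl C19 alcohol. The synthesis is hard because of the congestion around C8–C9–C10, the three oxygenated quaternary carbons, and the need for absolute control at two distant sites (C4/C5/C10 and C13). The strategy rests on one feature: C4 carries its only oxidised carbon, C19, on the same face as the C10 methyl across the trans A/B junction. Read as a cyclohexene adduct, ring A therefore has an ester-level carbon on C4 cis to the C5–C6 bond. That is the imprint of a (Z)-2-methyl enoate (C4=C5) adding to a diene C10=C1–C2=C3 whose terminus C10 bears the angular methyl and, through C9, the four-carbon tether that becomes ring B.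

## Retrosynthetic reasoning

Ring D is opened first. Cutting the O–C15 bond of 42 gives the homopropargylic alcohol 41. The enol ether is the most acid-sensitive group, so it is made last, by an endo-selective alkynol cycloisomerisation in a basic medium, when no protecting group remains to be removed.

Compounds 41, 40, 39 and 38 differ only in protecting groups and oxidation level. The two p-methoxybenzyl ethers of 40 are cleaved oxidatively while no enol ether is present. The tertiary acetate comes from ketol 39, and the C7 ketone from the 7β-alcohol of 38. The C7 oxygen is kept as an alcohol up to 38 because it is needed as a directing group one step earlier.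

In 38 the C9–O bond of ring C is cut and the C8–O bond is traced back to an alkene. The trans-diaxial pair 8β-O/9α-O is the signature of an anti opening of an 8β,9β-epoxide (37) at C9 by the C13 hydroxyl of 36. The forward reaction must put the epoxide on the hindered β face, which the 7β-hydroxyl of 36 ensures by delivering the oxidant. It must also open the epoxide at C9 and not at C8, which the five-membered ring size and chelation of the epoxy alcohol ensure. C8 and C9 are both set here, and C13 is not touched.

Compound 36 comes from enone 34 through 35 by carbonyl reduction and desilylation. The C13 hydroxyl stays silylated until the enone is gone, because a free tertiary alcohol four atoms from C9 could add to the enone.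

The C9–C11 bond of 34 is cut next. Addition of the alkyllithium 32, made from iodide 31, to the C9 carbonyl of enone 21 gives 33. An oxidative 1,3-transposition then moves the oxygen to C7 and leaves the side chain on a tetrasubstituted C8=C9 alkene. This is preferred to a cross-coupling at C9 followed by allylic oxidation, because the transposition places the C7 oxygen without having to choose between the allylic positions C7, C11 and C17. It is convergent and brings C13 in already configured.

Fragment 31 goes back through 30 and 29 to epoxy alcohol 28. The quaternary carbinol C13 is the distal epoxide carbon of 28. A hydride delivered to C12 leaves the C13–O bond intact. The asymmetric epoxidation of the trisubstituted enynol 27 sets that centre under reagent control. The alkene geometry of 27 comes from the trans-hydroalumination–iodination of 23 (through 24 to 25) and coupling with 26. Compound 23 is the mono-ether of 22.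

Enone 21 comes from ketone 18 by methylation at C8 (19) and dehydrogenation through 20. Ketone 18 comes from the cycloadduct 13 by hydrogenation (14), ester reduction (15), protection (16), desilylation (17) and oxidation. These steps only adjust groups. The C9 carbinol that controlled the cycloaddition becomes the carbonyl on which the C8 methyl and the side chain are hung.

The central cut is made in 13. Breaking C3–C4 and C5–C10 is a retro-[4+2] that opens rings A and B together and leads to triene 12. The cut is made here because these two bonds connect the two quaternary carbons of ring A to the ring fusion, so three stereocentres (C4, C5, C10) arise in one step. C19 can be the ester that activates the dienophile, and the only additional stereocentre needed, C9, is a carbinol that is later oxidised and so costs nothing. The forward reaction must be trans-selective, with the ester exo, and must take place on the face dictated by C9.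

The C4=C5 bond of 12 is cut by a Z-selective olefination of aldehyde 10 with phosphonate 11. Compound 10 comes from acetal 9, the silyl ether of alcohol 8. The C9 stereocentre of 8 is made by enantioselective reduction of dienone 7, the one place where absolute configuration enters the decalin half.

Dienone 7 is cut at C8–C9 into Weinreb amide 4 and the Grignard reagent 6 from chloroacetal 5. Amide 4 comes from ester 3. The (E)-geometry of 3, which places the future C20 methyl cis to C2, is set by the Wittig reaction of 1 with 2.

## Alternatives that were turned down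

Alternative 1: The C9–O bond of ring C is disconnected, going back from the 9,13-epoxy diol A2 to the 7β-hydroxy-8β,9β-epoxide A1. In the forward step Ti(OiPr)4 chelates the epoxy alcohol and the C13 tertiary hydroxyl attacks C9 from the α face. This is a sound way to fix C8 and C9: the 7β-hydroxyl controls the epoxide face, the anti opening gives the diaxial 8β-OH/9α-O pair, and the oxygen at C7 is needed in any case. On this point the alternative is exactly as strong as the chosen route, which uses the same logic late (A2 differs from 38 only in protecting groups). As a strategy, however, it leaves open how the trans-decalin with the quaternary C4 carrying C19, the C5 and C10 centres and the C9 handle is obtained, and that is where most of the skeletal difficulty lies. The chosen strategy answers that question with one cycloaddition that sets C4, C5 and C10 and delivers C9 at the right oxidation level. In step count the two are comparable once a decalin synthesis is added to Alternative 1.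

Alternative 2: The C8–C9 and C13–C16 bonds are disconnected, going back from the oxanorbornadiene enone A4 to the furan ynone A3. In the forward step the C7 ynone on ring A adds across furan carbons C9 and C13 in an intramolecular Diels–Alder reaction, which closes ring B and the oxygen-bridged ring C. Its strength is real: one step forms the C9–O–C13 bridge, makes both spiro carbons quaternary and fixes their relative configuration by the suprafacial addition. On this point it is stronger than the chosen route, which needs a separate asymmetric epoxidation for C13 and a directed epoxidation for C9. Against it: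
- A3 already contains ring A with C4, C5 and C10 in place, two of them quaternary, and making that ring is the problem the chosen key step solves.
- The face of the furan that is attacked, and hence C9 relative to C10, is controlled only by the adjacent quaternary carbon.
- Furan cycloadditions are reversible.
- After the cycloaddition the C8=C16 bond must be cleaved in the presence of the strained C11=C12 bond, C17 must be added to a 7,8-dicarbonyl system with regio- and face control, and C8 must end up with β-oxygen.

The chosen strategy gives up the elegance of the bridge for a decalin synthesis whose stereochemistry follows from alkene geometry, and for an 8,9-functionalisation whose outcome is dictated by an anti epoxide opening.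

Alternative 3: The C4–C5 and C9–C10 bonds are disconnected, going back from the decalin keto ester A6 to the acyclic polyene β-keto ester A5. In the forward step Mn(OAc)3 generates the C4 radical, two 6-endo cyclisations close rings A and B, and Cu(OAc)2 oxidises the C8 radical to the 8(17)-alkene. For the carbon skeleton this is the most step-economic of all: one step gives both rings, the axial C19 ester, C5, C10 and C9, and the C11–C13 chain is already attached. On step count to a labdane skeleton it is stronger than the chosen route. Against it for this target: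
- C3 carries a ketone that must be removed.
- C9 is formed as a C–H centre although the target needs a tertiary ether there, so the 8(17)-alkene must be isomerised and C9 oxidised afterwards.
- C13 arrives as a masked methyl ketone. Turning it into the quaternary C13 with C14, C16 and the ether oxygen in a defined configuration has no control element, because it is remote from every stereocentre.
- The absolute configuration depends on a stoichiometric auxiliary and on the diastereoselectivity of a radical cascade.

The chosen strategy is longer to the decalin, but it delivers C9 as a carbonyl precursor, needs no deoxygenation, takes its chirality from one catalytic reduction, and introduces C13 by reagent control in a separate fragment.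

Key step: step 8

## Route

Remark on the chemistry: locants C1–C20 are those of the labdane skeleton and are used for all intermediates; α is the face of H5 and β the face of the C10 methyl group.

Step 1
Reactants: 1 acrolein; 2 ethyl 2-(triphenylphosphoranylidene)propanoate
Product: 3 ethyl (2E)-2-methylpenta-2,4-dienoate
Conditions: CH2Cl2, 0 °C → rt
Reagents that add atoms: none
Why: Wittig olefination with a stabilised α-branched ylide gives the (E)-enoate, ester trans to the vinyl group, so the future C20 methyl is cis to C2 as the diene requires.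

Step 2
Reactants: 3 ethyl (2E)-2-methylpenta-2,4-dienoate
Product: 4 (2E)-N-methoxy-N,2-dimethylpenta-2,4-dienamide
Conditions: MeNHOMe·HCl, iPrMgCl, THF, −20 °C
Reagents that add atoms: N,O-dimethylhydroxylamine hydrochloride, CNOC.Cl
Why: Weinreb amide formation by aminolysis of the ester with the chloromagnesium amide; the α-methyl group disfavours conjugate addition to the dienoate.

Step 3
Reactants: 4 (2E)-N-methoxy-N,2-dimethylpenta-2,4-dienamide; 5 4-chloro-1,1-dimethoxybutane
Product: 7 (3E)-9,9-dimethoxy-4-methylnona-1,3-dien-5-one, via alkylmagnesium chloride 6 (not isolated)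
Conditions: 5, Mg, I2 (cat.), THF, reflux; then 4, 0 °C; aq. NH4Cl
Reagents that add atoms: none
Why: Grignard acylation of a Weinreb amide; the chelated tetrahedral intermediate prevents over-addition and the C8–C9 bond is formed while the acetal (masked C5 aldehyde) is inert.

Step 4
Reactants: 7 (3E)-9,9-dimethoxy-4-methylnona-1,3-dien-5-one
Product: 8 (3E,5S)-9,9-dimethoxy-4-methylnona-1,3-dien-5-ol
Conditions: (R)-2-methyl-CBS-oxazaborolidine (20 mol %), catecholborane, toluene, −78 °C
Reagents that add atoms: none
Why: Corey–Bakshi–Shibata reduction; the α-branched dienyl group acts as the large and the primary alkyl chain as the small substituent, so the (R)-catalyst should give the (S)-carbinol (C9), and catecholborane at low temperature reduces the carbonyl much faster than it hydroborates the diene.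

Step 5
Reactants: 8 (3E,5S)-9,9-dimethoxy-4-methylnona-1,3-dien-5-ol
Product: 9 tert-butyl{[(3E,5S)-9,9-dimethoxy-4-methylnona-1,3-dien-5-yl]oxy}dimethylsilane
Conditions: TBSCl, imidazole, DMF, rt
Reagents that add atoms: tert-butyldimethylsilyl chloride, CC(C)(C)[Si](C)(C)Cl
Why: Standard silylation of a secondary allylic alcohol; the bulky silyl ether is the control element of the cycloaddition.

Step 6
Reactants: 9 tert-butyl{[(3E,5S)-9,9-dimethoxy-4-methylnona-1,3-dien-5-yl]oxy}dimethylsilane
Product: 10 (5S,6E)-5-[(tert-butyldimethylsilyl)oxy]-6-methylnona-6,8-dienal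
Conditions: PPTS (cat.), acetone/H2O, 40 °C
Reagents that add atoms: water, O
Why: Acid-catalysed hydrolysis of an acyclic dimethyl acetal proceeds under conditions too mild to desilylate or ionise the dienylic silyl ether.

Step 7
Reactants: 10 (5S,6E)-5-[(tert-butyldimethylsilyl)oxy]-6-methylnona-6,8-dienal; 11 methyl 2-[bis(2,2,2-trifluoroethoxy)phosphoryl]propanoate
Product: 12 methyl (2Z,7S,8E)-7-[(tert-butyldimethylsilyl)oxy]-2,8-dimethylundeca-2,8,10-trienoate
Conditions: KN(SiMe3)2, 18-crown-6, THF, −78 °C
Reagents that add atoms: none
Why: Still–Gennari olefination; the electron-poor phosphonate and the dissociated potassium enolate make elimination faster than equilibration, which gives the (Z)-2-methyl enoate with the ester cis to C6.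

Step 8
Reactants: 12 methyl (2Z,7S,8E)-7-[(tert-butyldimethylsilyl)oxy]-2,8-dimethylundeca-2,8,10-trienoate
Product: 13 trans-octalin ester: methyl 9β-[(tert-butyldimethylsilyl)oxy]-4α,10β-dimethyl-5α-H-octal-1-ene-4β-carboxylate (C1=C2; C19 = ester carbon)
Conditions: toluene (0.01 M), BHT, sealed tube, 170–180 °C
Reagents that add atoms: none
Why: A concerted, suprafacial thermal [4+2] cycloaddition joins C3 to C4 and C10 to C5; the closest known reaction type is the thermal intramolecular Diels–Alder reaction of deca-1,7,9-trienoates, including terpene cases with the future angular methyl on the tethered diene terminus, which gives trans-fused octalins. Ring A is the new cyclohexene closed by the cycloaddition itself (both new σ bonds lie in it), and ring B is closed at the same moment by the C5–C10 bond as the four-carbon tether C6–C9 folds into a chair (six-membered, tether anti to the diene). C4 is set by the Z geometry of the enoate: the ester stays cis to C6 and so ends β and axial, with the C18 methyl α. C5 and C10 are set relative to each other by the anti transition state, in which H5 and the C18 methyl lie under the diene and the ester points away (exo), which gives 5α-H and 10β-CH3. The absolute sense of all three comes from C9: the chair with the bulky silyloxy group equatorial (β) should be preferred to the one in which it is axial and pressed against C7 and the dienophile. The step needs exo-ester/anti selectivity over the endo/syn mode that leads to the cis-octalin; the α-methyl of the dienophile, which like the methyl of a methacrylate competes for the endo position, and the absence of any Lewis acid work in that direction. It also needs the cycloaddition to be faster than the 1,5-hydrogen shift open to a diene with an inside methyl group, hence high dilution, a radical inhibitor and the lowest workable temperature. The other trans-fused cycloadduct must be removed here by chromatography, because after oxidation of C9 it would become the enantiomer of 18.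

Step 9
Reactants: 13 trans-octalin ester
Product: 14 methyl 9β-[(tert-butyldimethylsilyl)oxy]-4α,10β-dimethyl-5α-H-decalin-4β-carboxylate
Conditions: H2 (1 atm), Pd/C, EtOAc, rt
Reagents that add atoms: none
Why: Heterogeneous hydrogenation of the only alkene (cis-disubstituted C1=C2); no stereocentre is formed and the silyl ether is stable in ethyl acetate.

Step 10
Reactants: 14 saturated ester
Product: 15 {9β-[(tert-butyldimethylsilyl)oxy]-4α,10β-dimethyl-5α-H-decalin-4β-yl}methanol (C19 alcohol)
Conditions: LiAlH4, THF, 0 °C → rt
Reagents that add atoms: none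
Why: Hydride reduction of the hindered axial ester to the neopentyl C19 alcohol; nothing else in the molecule is reducible.

Step 11
Reactants: 15 C19 alcohol
Product: 16 9β-[(tert-butyldimethylsilyl)oxy]-19-[(4-methoxybenzyl)oxy] decalin (4α,10β-dimethyl, 5α-H)
Conditions: NaH, PMBCl, Bu4NI (cat.), DMF, 0 °C → rt
Reagents that add atoms: 4-methoxybenzyl chloride, COc1ccc(CCl)cc1
Why: Williamson etherification; the p-methoxybenzyl ether survives bases, fluoride and the oxidants used later and can be removed oxidatively before the acid-labile enol ether exists.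

Step 12
Reactants: 16 silyl PMB diether
Product: 17 19-[(4-methoxybenzyl)oxy]-4α,10β-dimethyl-5α-H-decalin-9β-ol
Conditions: Bu4NF, THF, 60 °C
Reagents that add atoms: none
Why: Fluoride cleavage of the hindered secondary silyl ether; the benzyl-type ether is unaffected.

Step 13
Reactants: 17 C9 alcohol
Product: 18 19-[(4-methoxybenzyl)oxy]-4α,10β-dimethyl-5α-H-decalin-9-one
Conditions: Dess–Martin periodinane, NaHCO3, CH2Cl2, rt
Reagents that add atoms: none
Why: Dess–Martin oxidation of the secondary alcohol under buffered, non-epimerising conditions; the C9 stereocentre has done its work and is removed.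

Step 14
Reactants: 18 C9 ketone
Product: 19 8-methyl ketone: 19-[(4-methoxybenzyl)oxy]-4α,8,10β-trimethyl-5α-H-decalin-9-one (C8 epimers)
Conditions: LiN(iPr)2, THF, −78 °C; MeI, −78 → 0 °C
Reagents that add atoms: iodomethane, CI
Why: Kinetic enolate alkylation introduces C17; only C8 can be enolised because C10 is quaternary, and the C8 configuration is immaterial because C8 becomes sp2 in the next step.

Step 15
Reactants: 19 8-methyl ketone
Product: 21 enone: 19-[(4-methoxybenzyl)oxy]-4α,8,10β-trimethyl-5α-H-octal-7-en-9-one (C7=C8), via trimethylsilyl enol ether 20 (not isolated)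
Conditions: TMSOTf, Et3N, CH2Cl2, 0 °C; then Pd(OAc)2, MeCN, rt
Reagents that add atoms: none
Why: Saegusa–Ito dehydrogenation; soft enolisation gives the only possible silyl enol ether (C8=C9), and the oxa-π-allyl palladium species eliminates a C7 hydrogen to give the endocyclic 2-methyl enone, as 2-methylcyclohexanone does.

Step 16
Reactants: 22 but-2-yne-1,4-diol
Product: 23 4-[(4-methoxybenzyl)oxy]but-2-yn-1-ol
Conditions: 22 (3 equiv), NaH (1 equiv), PMBCl (1 equiv), Bu4NI (cat.), THF/DMF, 0 °C → rt
Reagents that add atoms: 4-methoxybenzyl chloride, COc1ccc(CCl)cc1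
Why: Mono-alkylation of a symmetric diol with the diol in excess; the ether oxygen becomes the C16 oxygen.

Step 17
Reactants: 23 4-[(4-methoxybenzyl)oxy]but-2-yn-1-ol
Product: 25 (2Z)-3-iodo-4-[(4-methoxybenzyl)oxy]but-2-en-1-ol, via cyclic vinylalanate 24 (not isolated)
Conditions: NaAlH2(OCH2CH2OMe)2, THF, 0 °C; EtOAc; then I2, THF, −78 °C
Reagents that add atoms: iodine, II
Why: Hydroxyl-directed trans-hydroalumination of a propargylic alcohol places aluminium on the distal carbon in a five-membered alkoxyalanate; iodinolysis with retention gives the (Z)-3-iodo allylic alcohol as one regio- and stereoisomer.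

Step 18
Reactants: 25 (2Z)-3-iodo-4-[(4-methoxybenzyl)oxy]but-2-en-1-ol; 26 ethynyltrimethylsilane
Product: 27 (2E)-3-{[(4-methoxybenzyl)oxy]methyl}-5-(trimethylsilyl)pent-2-en-4-yn-1-ol
Conditions: Pd(PPh3)2Cl2 (3 mol %), CuI (6 mol %), Et3N, THF, rt
Reagents that add atoms: none
Why: Sonogashira coupling of a vinyl iodide proceeds with retention of alkene geometry, so the alkynyl group is cis to the hydroxymethyl group.

Step 19
Reactants: 27 (2E)-enynol
Product: 28 [(2R,3R)-3-{[(4-methoxybenzyl)oxy]methyl}-3-[(trimethylsilyl)ethynyl]oxiran-2-yl]methanol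
Conditions: Ti(OiPr)4 (10 mol %), D-(−)-diethyl tartrate (12 mol %), t-BuOOH, 4 Å MS, CH2Cl2, −20 °C
Reagents that add atoms: tert-butyl hydroperoxide, CC(C)(C)OO
Why: Sharpless asymmetric epoxidation of a 3,3-disubstituted allylic alcohol; the D-(−)-tartrate complex delivers oxygen to the face that gives the (2R,3R)-epoxide, whose C3–O bond becomes the C13–O bond of the target with R configuration.

Step 20
Reactants: 28 (2R,3R)-epoxy alcohol
Product: 29 (3R)-3-{[(4-methoxybenzyl)oxy]methyl}-5-(trimethylsilyl)pent-4-yne-1,3-diol
Conditions: NaAlH2(OCH2CH2OMe)2 (1.1 equiv), THF, −20 → 0 °C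
Reagents that add atoms: none
Why: Regioselective reductive opening of a 2,3-epoxy alcohol; the alkoxyaluminate on the primary hydroxyl delivers hydride intramolecularly to C2 (C12), and the fully substituted C3 (C13) cannot be attacked, so its C–O bond and configuration are kept and a 1,3-diol results.

Step 21
Reactants: 29 (3R)-1,3-diol
Product: 30 (3R)-1-iodo-3-{[(4-methoxybenzyl)oxy]methyl}-5-(trimethylsilyl)pent-4-yn-3-ol
Conditions: I2, PPh3, imidazole, CH2Cl2, 0 °C
Reagents that add atoms: iodine, II
Why: Appel-type iodination is selective for the primary hydroxyl; the tertiary propargylic alcohol does not form a reactive oxyphosphonium species.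

Step 22
Reactants: 30 iodo alcohol
Product: 31 triethyl{[(3R)-1-iodo-3-{[(4-methoxybenzyl)oxy]methyl}-5-(trimethylsilyl)pent-4-yn-3-yl]oxy}silane
Conditions: TESOTf, 2,6-lutidine, CH2Cl2, −78 → 0 °C
Reagents that add atoms: triethylsilyl trifluoromethanesulfonate, CC[Si](CC)(CC)OS(=O)(=O)C(F)(F)F
Why: Silylation of the tertiary alcohol with a silyl triflate; the triethylsilyl group is large enough to resist 1,4 O→C silyl migration in the derived organolithium and small enough to be removed by fluoride later.

Step 23
Reactants: 21 enone; 31 iodide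
Product: 33 (13R)-16,19-bis[(4-methoxybenzyl)oxy]-13-[(triethylsilyl)oxy]-15-(trimethylsilyl)labd-7-en-14-yn-9-ol (C9 epimers), via alkyllithium 32 (not isolated)
Conditions: 31 (1.3 equiv), t-BuLi (2.1 equiv per iodide), Et2O, −78 °C; then 21, −78 → −20 °C
Reagents that add atoms: none
Why: Iodine–lithium exchange and 1,2-addition of a primary alkyllithium to the enone carbonyl form the C9–C11 bond; C9 has no α-hydrogen on either side, a hard nucleophile adds 1,2, and the C9 configuration is irrelevant because both epimers converge in the next step.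

Step 24
Reactants: 33 tertiary allylic alcohol
Product: 34 (13R)-16,19-bis[(4-methoxybenzyl)oxy]-13-[(triethylsilyl)oxy]-15-(trimethylsilyl)labd-8-en-14-yn-7-one
Conditions: pyridinium chlorochromate [C5H5NH][CrO3Cl], NaOAc, 4 Å MS, CH2Cl2, rt
Reagents that add atoms: none
Why: Babler–Dauben oxidative transposition; the chromate ester of the tertiary allylic alcohol undergoes a [3,3] shift to C7 and is oxidised there, which puts the ketone at C7 and the side chain on the tetrasubstituted C8=C9 alkene.

Step 25
Reactants: 34 enone
Product: 35 (7β,13R)-16,19-bis[(4-methoxybenzyl)oxy]-13-[(triethylsilyl)oxy]-15-(trimethylsilyl)labd-8-en-14-yn-7-ol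
Conditions: NaBH4, CeCl3·7H2O, MeOH/THF, −40 °C
Reagents that add atoms: none
Why: Luche 1,2-reduction; hydride should enter axially from the α face, away from the β-face congestion, to give the pseudo-equatorial 7β-alcohol that will direct the epoxidation.

Step 26
Reactants: 35 silylated allylic alcohol
Product: 36 (7β,13R)-16,19-bis[(4-methoxybenzyl)oxy]labd-8-en-14-yne-7,13-diol
Conditions: Bu4NF, THF, 0 °C → rt
Reagents that add atoms: none
Why: Fluoride cleaves the alkynyl C–Si bond and the tertiary silyl ether while the benzyl-type ethers stay; the C13 hydroxyl is freed only now because next to the enone of 34 it could add in conjugate fashion.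

Step 27
Reactants: 36 diol
Product: 38 (7β,8β,9α,13R)-9,13-epoxy-16,19-bis[(4-methoxybenzyl)oxy]labd-14-yne-7,8-diol, via epoxy diol 37 (not isolated)
Conditions: VO(acac)2 (10 mol %), t-BuOOH, CH2Cl2, 0 °C → rt; then Ti(OiPr)4, rt
Reagents that add atoms: tert-butyl hydroperoxide, CC(C)(C)OO
Why: Vanadium-catalysed hydroxyl-directed epoxidation: the allylic 7β-alkoxide bound to vanadium delivers oxygen syn, to the β face of C8=C9 despite the C10 methyl (as with steroidal 4-en-3β-ols), giving the 8β,9β-epoxide 37. The titanium-chelated 2,3-epoxy alcohol is then opened at its distal carbon C9 by the C13 hydroxyl in a 5-exo, anti (trans-diaxial) attack from the α face, which sets 9α-O and leaves 8β-OH; C13 is not involved in bond breaking and keeps its configuration.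

Step 28
Reactants: 38 spiro diol
Product: 39 (8β,9α,13R)-9,13-epoxy-8-hydroxy-16,19-bis[(4-methoxybenzyl)oxy]labd-14-yn-7-one
Conditions: Dess–Martin periodinane, NaHCO3, CH2Cl2, rt
Reagents that add atoms: none
Why: Dess–Martin oxidation takes the secondary 7-hydroxyl to the ketone; the tertiary 8-hydroxyl is inert and the non-acidic reagent does not cleave the glycol.

Step 29
Reactants: 39 tertiary ketol
Product: 40 (8β,9α,13R)-8-acetoxy-9,13-epoxy-16,19-bis[(4-methoxybenzyl)oxy]labd-14-yn-7-one
Conditions: Ac2O, DMAP, Et3N, CH2Cl2, 40 °C
Reagents that add atoms: acetic anhydride, CC(=O)OC(C)=O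
Why: DMAP-catalysed acylation of a tertiary α-ketol through the N-acetylpyridinium ion; no other free hydroxyl is present.

Step 30
Reactants: 40 bis-PMB ether
Product: 41 (8β,9α,13R)-8-acetoxy-9,13-epoxy-16,19-dihydroxylabd-14-yn-7-one
Conditions: DDQ, CH2Cl2/pH 7 buffer, 0 °C → rt
Reagents that add atoms: none
Why: Oxidative cleavage of both p-methoxybenzyl ethers by benzylic hydride abstraction and hydrolysis of the oxocarbenium ions; it is done before ring D exists because an enol ether would not survive the quinone, and the neutral buffer protects the tertiary acetate.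

Step 31
Reactants: 41 alkynyl diol
Product: 42 target: (8β,9α,13R)-8-acetoxy-9,13;15,16-diepoxy-19-hydroxylabd-14-en-7-one
Conditions: Mo(CO)6 (30 mol %), Et3N, Et2O, hν (350 nm), rt
Reagents that add atoms: none
Why: Molybdenum-catalysed endo cycloisomerisation of a homopropargylic alcohol: the photogenerated (Et3N)Mo(CO)5 converts the terminal alkyne into a vinylidene, the C16 hydroxyl adds to the carbene carbon C15, and protodemetalation gives the 2,3-dihydrofuran. The basic medium preserves enol ether, acetate and ketone, and the C19 hydroxyl is too far from the alkyne to compete.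

## Compound list

1 | acrolein | C=CC=O | starting material
2 | ethyl 2-(triphenylphosphoranylidene)propanoate | CCOC(=O)C(C)=P(c1ccccc1)(c1ccccc1)c1ccccc1 | starting material
3 | ethyl (2E)-2-methylpenta-2,4-dienoate | C=C/C=C(\C)C(=O)OCC | intermediate
4 | (2E)-N-methoxy-N,2-dimethylpenta-2,4-dienamide | C=C/C=C(\C)C(=O)N(C)OC | intermediate
5 | 4-chloro-1,1-dimethoxybutane | COC(CCCCl)OC | starting material
6 | (4,4-dimethoxybutyl)magnesium chloride | COC(CCC[Mg]Cl)OC | intermediate
7 | (3E)-9,9-dimethoxy-4-methylnona-1,3-dien-5-one | C=C/C=C(\C)C(=O)CCCC(OC)OC | intermediate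
8 | (3E,5S)-9,9-dimethoxy-4-methylnona-1,3-dien-5-ol | C=C/C=C(\C)[C@@H](O)CCCC(OC)OC | intermediate
9 | tert-butyl{[(3E,5S)-9,9-dimethoxy-4-methylnona-1,3-dien-5-yl]oxy}dimethylsilane | C=C/C=C(\C)[C@@H](O[Si](C)(C)C(C)(C)C)CCCC(OC)OC | intermediate
10 | (5S,6E)-5-[(tert-butyldimethylsilyl)oxy]-6-methylnona-6,8-dienal | C=C/C=C(\C)[C@@H](O[Si](C)(C)C(C)(C)C)CCCC=O | intermediate
11 | methyl 2-[bis(2,2,2-trifluoroethoxy)phosphoryl]propanoate | COC(=O)C(C)P(=O)(OCC(F)(F)F)OCC(F)(F)F | starting material
12 | methyl (2Z,7S,8E)-7-[(tert-butyldimethylsilyl)oxy]-2,8-dimethylundeca-2,8,10-trienoate | C=C/C=C(\C)[C@@H](O[Si](C)(C)C(C)(C)C)CCC/C=C(/C)C(=O)OC | intermediate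
13 | methyl 9β-[(tert-butyldimethylsilyl)oxy]-4α,10β-dimethyl-5α-H-octal-1-ene-4β-carboxylate (trans-fused) | CC(C)(C)[Si](C)(C)O[C@H]1CCC[C@H]2[C@@](C)(C(=O)OC)CC=C[C@]12C | intermediate
14 | methyl 9β-[(tert-butyldimethylsilyl)oxy]-4α,10β-dimethyl-5α-H-decalin-4β-carboxylate | CC(C)(C)[Si](C)(C)O[C@H]1CCC[C@H]2[C@@](C)(C(=O)OC)CCC[C@]12C | intermediate
15 | {9β-[(tert-butyldimethylsilyl)oxy]-4α,10β-dimethyl-5α-H-decalin-4β-yl}methanol | CC(C)(C)[Si](C)(C)O[C@H]1CCC[C@H]2[C@@](C)(CO)CCC[C@]12C | intermediate
16 | 9β-[(tert-butyldimethylsilyl)oxy]-19-[(4-methoxybenzyl)oxy]-4α,10β-dimethyl-5α-H-decalin | CC(C)(C)[Si](C)(C)O[C@H]1CCC[C@H]2[C@@](C)(COCc3ccc(OC)cc3)CCC[C@]12C | intermediate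
17 | 19-[(4-methoxybenzyl)oxy]-4α,10β-dimethyl-5α-H-decalin-9β-ol | O[C@H]1CCC[C@H]2[C@@](C)(COCc3ccc(OC)cc3)CCC[C@]12C | intermediate
18 | 19-[(4-methoxybenzyl)oxy]-4α,10β-dimethyl-5α-H-decalin-9-one | O=C1CCC[C@H]2[C@@](C)(COCc3ccc(OC)cc3)CCC[C@]12C | intermediate
19 | 19-[(4-methoxybenzyl)oxy]-4α,8,10β-trimethyl-5α-H-decalin-9-one (C8 epimers) | CC1CC[C@H]2[C@@](C)(COCc3ccc(OC)cc3)CCC[C@]2(C)C1=O | intermediate
20 | 19-[(4-methoxybenzyl)oxy]-4α,8,10β-trimethyl-9-[(trimethylsilyl)oxy]-5α-H-octal-8-ene | C1(O[Si](C)(C)C)=C(C)CC[C@H]2[C@@](C)(COCc3ccc(OC)cc3)CCC[C@]12C | intermediate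
21 | 19-[(4-methoxybenzyl)oxy]-4α,8,10β-trimethyl-5α-H-octal-7-en-9-one | CC1=CC[C@H]2[C@@](C)(COCc3ccc(OC)cc3)CCC[C@]2(C)C1=O | intermediate
22 | but-2-yne-1,4-diol | OCC#CCO | starting material
23 | 4-[(4-methoxybenzyl)oxy]but-2-yn-1-ol | COc1ccc(COCC#CCO)cc1 | intermediate
24 | sodium 2,2-bis(2-methoxyethoxy)-3-{[(4-methoxybenzyl)oxy]methyl}-2,5-dihydro-1,2-oxaaluminol-2-uide (cyclic vinylalanate) | [Na+].COCCO[Al-]1(OCCOC)OCC=C1COCc1ccc(OC)cc1 | intermediate
25 | (2Z)-3-iodo-4-[(4-methoxybenzyl)oxy]but-2-en-1-ol | OC/C=C(\I)COCc1ccc(OC)cc1 | intermediate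
26 | ethynyltrimethylsilane | C#C[Si](C)(C)C | starting material
27 | (2E)-3-{[(4-methoxybenzyl)oxy]methyl}-5-(trimethylsilyl)pent-2-en-4-yn-1-ol | OC/C=C(\C#C[Si](C)(C)C)COCc1ccc(OC)cc1 | intermediate
28 | [(2R,3R)-3-{[(4-methoxybenzyl)oxy]methyl}-3-[(trimethylsilyl)ethynyl]oxiran-2-yl]methanol | OC[C@H]1O[C@]1(C#C[Si](C)(C)C)COCc1ccc(OC)cc1 | intermediate
29 | (3R)-3-{[(4-methoxybenzyl)oxy]methyl}-5-(trimethylsilyl)pent-4-yne-1,3-diol | OCC[C@@](O)(C#C[Si](C)(C)C)COCc1ccc(OC)cc1 | intermediate
30 | (3R)-1-iodo-3-{[(4-methoxybenzyl)oxy]methyl}-5-(trimethylsilyl)pent-4-yn-3-ol | ICC[C@@](O)(C#C[Si](C)(C)C)COCc1ccc(OC)cc1 | intermediate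
31 | triethyl{[(3R)-1-iodo-3-{[(4-methoxybenzyl)oxy]methyl}-5-(trimethylsilyl)pent-4-yn-3-yl]oxy}silane | ICC[C@@](O[Si](CC)(CC)CC)(C#C[Si](C)(C)C)COCc1ccc(OC)cc1 | intermediate
32 | [(3R)-3-{[(4-methoxybenzyl)oxy]methyl}-3-[(triethylsilyl)oxy]-5-(trimethylsilyl)pent-4-yn-1-yl]lithium | [Li]CC[C@@](O[Si](CC)(CC)CC)(C#C[Si](C)(C)C)COCc1ccc(OC)cc1 | intermediate
33 | (13R)-16,19-bis[(4-methoxybenzyl)oxy]-13-[(triethylsilyl)oxy]-15-(trimethylsilyl)labd-7-en-14-yn-9-ol (C9 epimers) | CC1=CC[C@H]2[C@@](C)(COCc3ccc(OC)cc3)CCC[C@]2(C)C1(O)CC[C@@](O[Si](CC)(CC)CC)(C#C[Si](C)(C)C)COCc1ccc(OC)cc1 | intermediate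
34 | (13R)-16,19-bis[(4-methoxybenzyl)oxy]-13-[(triethylsilyl)oxy]-15-(trimethylsilyl)labd-8-en-14-yn-7-one | C1(CC[C@@](O[Si](CC)(CC)CC)(C#C[Si](C)(C)C)COCc3ccc(OC)cc3)=C(C)C(=O)C[C@H]2[C@@](C)(COCc3ccc(OC)cc3)CCC[C@]12C | intermediate
35 | (7β,13R)-16,19-bis[(4-methoxybenzyl)oxy]-13-[(triethylsilyl)oxy]-15-(trimethylsilyl)labd-8-en-14-yn-7-ol | C1(CC[C@@](O[Si](CC)(CC)CC)(C#C[Si](C)(C)C)COCc3ccc(OC)cc3)=C(C)[C@@H](O)C[C@H]2[C@@](C)(COCc3ccc(OC)cc3)CCC[C@]12C | intermediate
36 | (7β,13R)-16,19-bis[(4-methoxybenzyl)oxy]labd-8-en-14-yne-7,13-diol | C1(CC[C@@](O)(C#C)COCc3ccc(OC)cc3)=C(C)[C@@H](O)C[C@H]2[C@@](C)(COCc3ccc(OC)cc3)CCC[C@]12C | intermediate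
37 | (7β,8β,9β,13R)-8,9-epoxy-16,19-bis[(4-methoxybenzyl)oxy]labd-14-yne-7,13-diol | [C@]12(CC[C@@](O)(C#C)COCc4ccc(OC)cc4)O[C@@]1(C)[C@@H](O)C[C@H]3[C@@](C)(COCc4ccc(OC)cc4)CCC[C@]23C | intermediate
38 | (7β,8β,9α,13R)-9,13-epoxy-16,19-bis[(4-methoxybenzyl)oxy]labd-14-yne-7,8-diol | O[C@@]1(C)[C@@H](O)C[C@H]2[C@@](C)(COCc3ccc(OC)cc3)CCC[C@]2(C)[C@@]12CC[C@@](C#C)(COCc3ccc(OC)cc3)O2 | intermediate
39 | (8β,9α,13R)-9,13-epoxy-8-hydroxy-16,19-bis[(4-methoxybenzyl)oxy]labd-14-yn-7-one | O[C@@]1(C)C(=O)C[C@H]2[C@@](C)(COCc3ccc(OC)cc3)CCC[C@]2(C)[C@@]12CC[C@@](C#C)(COCc3ccc(OC)cc3)O2 | intermediate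
40 | (8β,9α,13R)-8-acetoxy-9,13-epoxy-16,19-bis[(4-methoxybenzyl)oxy]labd-14-yn-7-one | CC(=O)O[C@@]1(C)C(=O)C[C@H]2[C@@](C)(COCc3ccc(OC)cc3)CCC[C@]2(C)[C@@]12CC[C@@](C#C)(COCc3ccc(OC)cc3)O2 | intermediate
41 | (8β,9α,13R)-8-acetoxy-9,13-epoxy-16,19-dihydroxylabd-14-yn-7-one | CC(=O)O[C@@]1(C)C(=O)C[C@H]2[C@@](C)(CO)CCC[C@]2(C)[C@@]12CC[C@@](C#C)(CO)O2 | intermediate
42 | (8β,9α,13R)-8-acetoxy-9,13;15,16-diepoxy-19-hydroxylabd-14-en-7-one | CC(=O)O[C@@]1(C)C(=O)C[C@H]2[C@@](C)(CO)CCC[C@]2(C)[C@@]12CC[C@]1(C=COC1)O2 | target

## Step count and least certain steps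

Total: 31 steps. Longest linear sequence: 24 steps (steps 1–15, then 23–31). The side-chain branch is steps 16–22.

Step 8 (key step). The most likely failure is a cycloaddition that is too slow. The inside methyl on the diene terminus makes the s-cis conformer costly and the dienophile is trisubstituted, so at the temperature required the 1,5-hydrogen shift of the diene and the endo-ester/syn pathway to the cis-octalin may compete. Incomplete facial bias from the C9 silyloxy group would add the other trans-fused series. The fallback replaces the singly activated Z-enoate by a doubly activated dienophile, which needs no alkene geometry and must put one ester endo in either transition state. It sets out from aldehyde 10. Knoevenagel condensation with dimethyl malonate (piperidine, AcOH) gives the alkylidene malonate F1, which should cyclise at a much lower temperature to the geminal diester F2. The less hindered equatorial (α) ester of F2 is reduced selectively with LiAlH(OtBu)3 to the hydroxy ester F3, because the axial ester is shielded by the C10 methyl. The primary alcohol is converted into the iodide F4 (I2, PPh3, imidazole, toluene, 80 °C) and reduced with Bu3SnH and AIBN. This gives the C18 methyl and the route is rejoined at 13.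

Step 27. The tetrasubstituted, β-hindered alkene may be epoxidised so slowly that oxidation of the allylic alcohol back to enone 34 takes over. Alternatively the tertiary epoxide may ionise at C9 and eliminate or rearrange before the C13 hydroxyl is aligned. The fallback forms the C9–O bond first and the C8 oxygen second. From 36, Re2O7 (cat., CH2Cl2) ionises the allylic alcohol, and the C13 hydroxyl captures the allyl cation at C9 in a reversible 5-exo closure that should settle on the isomer with C11 equatorial, the 9α,13-epoxy-7-ene F5. Dihydroxylation of the C7=C8 bond with OsO4 (cat.) and N-methylmorpholine N-oxide, anti to the allylic C9–O bond, would then give the 7β,8β-diol and rejoin the route at 38. The face selectivity of this dihydroxylation is less secure than that of the directed epoxidation, which is why it is only the reserve.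

Step 23. The C9 carbonyl is flanked by the quaternary C10 and the substituted C8, so the basic alkyllithium may deprotonate at C6 or add in 1,4 fashion instead of adding to C9. In step 24 the tertiary chromate may eliminate toward C11 instead of rearranging. The fallback replaces the carbonyl addition and transposition by cross-coupling and allylic oxidation. Ketone 19 is converted into the enol triflate F6 (KN(SiMe3)2, PhNTf2). Iodide 31 is converted with zinc dust and LiCl into the alkylzinc iodide F7. Negishi coupling (Pd(dppf)Cl2, THF) gives the 8-ene F8. Allylic oxidation of the ring methylene C7 with CrO3·3,5-dimethylpyrazole then gives the enone and rejoins the route at 34. The price is a choice between three allylic positions in the last operation.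

Step 29. Acylation of the axial tertiary ketol, 1,3-diaxial to the C10 methyl and next to the spiro centre, may be so slow that enol acetate formation at C6 competes under forcing conditions. The fallback acetylates before the oxidation and lets stereoelectronics choose the oxygen. Diol 38 is converted with trimethyl orthoacetate and PPTS into the cyclic orthoacetate F9. Mild aqueous acid opens it to the axial ester, the 8β-acetoxy-7β-ol F10, because the hemi-orthoester collapses with cleavage of the bond to the equatorial oxygen. Immediate Dess–Martin oxidation of the free 7β-hydroxyl, before the acetyl group can migrate, rejoins the route at 40.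

Step 20. The newly formed tertiary propargylic alkoxide may be hydroaluminated, or hydride may be delivered to the alkyne terminus with SN2′ opening of the alkynyl epoxide to an allene; both amount to over-reduction. The fallback avoids hydride reagents. Epoxy alcohol 28 is converted into the epoxy iodide F11 (I2, PPh3, imidazole). Zinc dust in refluxing ethanol opens it reductively to the tertiary vinyl carbinol F12 with the C13–O bond intact. Hydroboration of the vinyl group with 9-BBN and oxidation with NaBO3·4H2O then gives the 1,3-diol and rejoins the route at 29.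

## Further compounds

F1 | step 8 | dimethyl 2-[(5S,6E)-5-[(tert-butyldimethylsilyl)oxy]-6-methylnona-6,8-dien-1-ylidene]propanedioate | C=C/C=C(\C)[C@@H](O[Si](C)(C)C(C)(C)C)CCCC=C(C(=O)OC)C(=O)OC
F2 | step 8 | dimethyl 9β-[(tert-butyldimethylsilyl)oxy]-10β-methyl-5α-H-octal-1-ene-4,4-dicarboxylate | CC(C)(C)[Si](C)(C)O[C@H]1CCC[C@H]2C(C(=O)OC)(C(=O)OC)CC=C[C@]12C
F3 | step 8 | methyl 9β-[(tert-butyldimethylsilyl)oxy]-4α-(hydroxymethyl)-10β-methyl-5α-H-octal-1-ene-4β-carboxylate | CC(C)(C)[Si](C)(C)O[C@H]1CCC[C@H]2[C@@](CO)(C(=O)OC)CC=C[C@]12C
F4 | step 8 | methyl 9β-[(tert-butyldimethylsilyl)oxy]-4α-(iodomethyl)-10β-methyl-5α-H-octal-1-ene-4β-carboxylate | CC(C)(C)[Si](C)(C)O[C@H]1CCC[C@H]2[C@@](CI)(C(=O)OC)CC=C[C@]12C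
F5 | step 27 | (9α,13R)-9,13-epoxy-16,19-bis[(4-methoxybenzyl)oxy]labd-7-en-14-yne | CC1=CC[C@H]2[C@@](C)(COCc3ccc(OC)cc3)CCC[C@]2(C)[C@@]12CC[C@@](C#C)(COCc3ccc(OC)cc3)O2
F6 | step 23 | 19-[(4-methoxybenzyl)oxy]-4α,8,10β-trimethyl-5α-H-octal-8-en-9-yl trifluoromethanesulfonate | C1(OS(=O)(=O)C(F)(F)F)=C(C)CC[C@H]2[C@@](C)(COCc3ccc(OC)cc3)CCC[C@]12C
F7 | step 23 | [(3R)-3-{[(4-methoxybenzyl)oxy]methyl}-3-[(triethylsilyl)oxy]-5-(trimethylsilyl)pent-4-yn-1-yl]zinc iodide | I[Zn]CC[C@@](O[Si](CC)(CC)CC)(C#C[Si](C)(C)C)COCc1ccc(OC)cc1
F8 | step 23 | (13R)-16,19-bis[(4-methoxybenzyl)oxy]-13-[(triethylsilyl)oxy]-15-(trimethylsilyl)labd-8-en-14-yne | C1(CC[C@@](O[Si](CC)(CC)CC)(C#C[Si](C)(C)C)COCc3ccc(OC)cc3)=C(C)CC[C@H]2[C@@](C)(COCc3ccc(OC)cc3)CCC[C@]12C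
F9 | step 29 | (7β,8β,9α,13R)-9,13-epoxy-7,8-[(1-methoxyethylidene)bis(oxy)]-16,19-bis[(4-methoxybenzyl)oxy]labd-14-yne | COC1(C)O[C@@]2(C)[C@@H](O1)C[C@H]3[C@@](C)(COCc4ccc(OC)cc4)CCC[C@]3(C)[C@@]25CC[C@@](C#C)(COCc4ccc(OC)cc4)O5
F10 | step 29 | (7β,8β,9α,13R)-8-acetoxy-9,13-epoxy-16,19-bis[(4-methoxybenzyl)oxy]labd-14-yn-7-ol | CC(=O)O[C@@]1(C)[C@@H](O)C[C@H]2[C@@](C)(COCc3ccc(OC)cc3)CCC[C@]2(C)[C@@]12CC[C@@](C#C)(COCc3ccc(OC)cc3)O2
F11 | step 20 | (2R,3S)-3-(iodomethyl)-2-{[(4-methoxybenzyl)oxy]methyl}-2-[(trimethylsilyl)ethynyl]oxirane | IC[C@H]1O[C@]1(C#C[Si](C)(C)C)COCc1ccc(OC)cc1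
F12 | step 20 | (3R)-3-{[(4-methoxybenzyl)oxy]methyl}-5-(trimethylsilyl)pent-1-en-4-yn-3-ol | C=C[C@@](O)(C#C[Si](C)(C)C)COCc1ccc(OC)cc1
A1 | alternative 1 | (7β,8β,9β,13R)-8,9-epoxy-16,19-bis[(tert-butyldimethylsilyl)oxy]labd-14-yne-7,13-diol | [C@]12(CC[C@@](O)(C#C)CO[Si](C)(C)C(C)(C)C)O[C@@]1(C)[C@@H](O)C[C@H]3[C@@](C)(CO[Si](C)(C)C(C)(C)C)CCC[C@]23C
A2 | alternative 1 | (7β,8β,9α,13R)-9,13-epoxy-16,19-bis[(tert-butyldimethylsilyl)oxy]labd-14-yne-7,8-diol | O[C@@]1(C)[C@@H](O)C[C@H]2[C@@](C)(CO[Si](C)(C)C(C)(C)C)CCC[C@]2(C)[C@@]12CC[C@@](C#C)(CO[Si](C)(C)C(C)(C)C)O2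
A3 | alternative 2 | ring A furan ynone: 1-[2-{5-[(4-methoxybenzyloxy)methyl]furan-2-yl}-2,6-dimethyl-6-{[(tert-butyldimethylsilyl)oxy]methyl}cyclohexyl]but-3-yn-2-one | C#CC(=O)C[C@H]1[C@@](C)(CO[Si](C)(C)C(C)(C)C)CCC[C@]1(C)c1ccc(COCc2ccc(OC)cc2)o1
A4 | alternative 2 | 7-oxanorbornadiene-fused ring B enone | O=C1C[C@H]2[C@@](C)(CO[Si](C)(C)C(C)(C)C)CCC[C@]2(C)[C@]34C=C[C@](COCc5ccc(OC)cc5)(O3)C=C14
A5 | alternative 3 | 8-phenylmenthyl (6E,10E)-2,7,11-trimethyl-13-(2-methyl-1,3-dioxolan-2-yl)-3-oxotrideca-6,10-dienoate | CC(C(=O)O[C@@H]1C[C@H](C)CC[C@H]1C(C)(C)c1ccccc1)C(=O)CC/C(C)=C/CC/C(C)=C/CCC1(C)OCCO1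
A6 | alternative 3 | trans-decalin 3-ketone with axial C19 8-phenylmenthyl ester and 8(17)-alkene | C=C1CC[C@H]2[C@@](C)(C(=O)O[C@@H]3C[C@H](C)CC[C@H]3C(C)(C)c3ccccc3)C(=O)CC[C@]2(C)[C@H]1CCC1(C)OCCO1
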